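Our closed, stirred vessel holds starting material and second substrate at a charge ratio of 1.05, together with enzyme, and its product readings have gone flat. The question is what stopped them.

- green: starting material 10 mM; second substrate 10.5 mM; enzyme 1 µM; the very flask that is asked about, followed so far
- flask: starting material 10 mM; second substrate 10.5 mM; enzyme 1.0 µM; time 12 min

green run (percent of the starting material charged): time / min: product / % = 0.833: 16.5; 1.33: 23.1; 2.00: 25.8; 2.50: 28.8; 4.00: 32.3; 6.00: 32.2; 10.0: 31.5

(readings scatter by 1 percentage point)

- product that was removed still counts
- additions bring no volume worth counting

- autumn: at 12 min add enzyme, 100% of the amount charged, then wait 6.0 min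
- summer: change nothing and wait 6.0 min more
- dusk: at 12 min take out 90% of the product then present, then wait 6.0 min
- spring: at 12 min add second substrate, 50.0% of the amount charged, then wait 6.0 min

* product, in percent of the starting material first charged, at 12 min
* the option that brings most further product ("none" if no option brings more than 2 percentage points) (autumn / summer / dusk / spring / none)
* product present, with what was taken out counted in, in percent of the starting material first charged, after dusk
* product present, with what was taken out counted in, in percent of the starting material first charged, after spring

Let a be the free starting material as a fraction of its charge.

1. The rule. We take the rate as enzyme times a times a, since the charge ratio is 1.05, and we let the enzyme die at first order (deactivation) with time constant τ. The reciprocal of a then climbs in step with the live enzyme. Integrating gives: reciprocal of a, minus one, equals D times (one minus exp(−t/τ)).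

2. The plateau. The last three readings average 32.0%, so D reads 0.471. This is the enzyme dose, the rise in the reciprocal of a that one charge of enzyme buys before it dies.

3. The first rung of the ladder. The reading at 2.00 min gives τ of about 1.49 min.

4. The next rungs. The wait of 6.0 min is 4.03 time constants, so a fresh charge can spend its dose within it. The asked time is 8.06 time constants, so we expect the flask to stand at 32.0% then.

5. The choice. A reversible stop also gives flat readings, so this run leaves the choice open, and we commit to lost enzyme. Summer, dusk and spring then stay near 32.0%. Autumn adds one dose, taking a to 0.515, a gain of 16 percentage points, so autumn is our pick.

The forecast gave 32% now, dusk as best, 48% after dusk and 42.5% after spring, “with the enzyme still working”.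

The flask gives 33.2% at the asked time, and autumn is best, gaining 17 points; dusk ends at 33.3% and spring at 33.3%. At 12.0 min, spent catalyst stands at >99.9% of the enzyme charged.

    starting material + enzyme ⇌ starting complex (K = 120 /M, k = 5.80 × 10⁵ /M/s)
    second substrate + starting complex ⇌ ternary complex (K = 33.0 /M, k = 2.90 × 10⁶ /M/s)
    ternary complex → enzyme + product (k = 290 /s)
    enzyme → spent catalyst (k = 0.0240 /s)

Applied to the simulated 33.2%, the dose D gives autumn a gain of 16 points.

A neighbour flask is charged with 0.0040 mM of enzyme, 4.00 times the enzyme of our flask, so with the same τ its dose is 1.88 and its product should be 65.3%. The computed neighbour flask gives 67.5%.

Readings and results are calculated on assumed constants, and the scatter is random.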